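At early times target rises nearly in step with free catalyst. At 0.250 h the east run, charged with 8 mM, reads 14%, and the south-east run, charged with 32 mM, reads 44%, a slope of 0.826 between the logarithms. We want the top of target in a flask lying between these two runs.

| flask | substrate | free catalyst | remark | time |
|---|---|---|---|---|
| east | 0.20 M | 8 mM | run made earlier |  |
| south-east | 0.20 M | 32 mM | run made earlier |  |
| south-west | 0.40 M | 16 mM | run made earlier |  |
| flask | 0.20 M | 16 mM |  | 3.0 h |

| run | time / h | target / % |
|---|---|---|
| east | 0.250 | 14 |
| east | 0.417 | 22 |
| east | 0.500 | 25 |
| east | 0.833 | 37 |
| east | 1.00 | 37 |
| east | 1.50 | 41 |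
| east | 2.50 | 37 |
| south-east | 0.250 | 44 |
| south-east | 0.417 | 58 |
| south-east | 0.500 | 56 |
| south-east | 0.833 | 52 |
| south-east | 1.00 | 55 |
| south-east | 1.50 | 52 |
| south-east | 2.50 | 39 |
| south-west | 0.250 | 19 |
| south-west | 0.500 | 31 |
| south-west | 0.833 | 39 |
| south-west | 1.33 | 34 |
| south-west | 2.50 | 31 |

(each reading ± 2 percentage points)

- the moment within 3.0 h at which there is most target
- the amount of target, in percent of the substrate charged, at that time



Suppose the loss of target needs no catalyst. Two limits can then be solved in the head. If loss far outruns making, target sits at making over loss, so the peak height goes with catalyst, slope one. If making far outruns loss, the peak stands at a ceiling of the making itself that does not move with catalyst, slope zero. The highest readings, 41% in the east run and 58% in the south-east run, grow with catalyst, but by a smaller ratio than catalyst does, so the slope must lie between these limits. In powers of ten, the peak climbs 0.151 while catalyst climbs 0.602, which gives 0.250. We call this m, the slope of log peak target against log catalyst, the peak order. Carried from the east reading, it gives the flask 48.8%.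

The tops are flat. Readings within 3 times the scatter of the highest span 0.833 h to 2.50 h in the east run and 0.417 h to 1.50 h in the south-east run. The logarithmic middle of these spans puts the flask's peak near 1.07 h.

The forecast gives 48% at 0.75 h, in its words “Interpolating geometrically to 16 mM”, a similar height to ours but earlier than our time.

The flask gives 50.3% at 1.05 h.

    substrate + free catalyst ⇌ catalyst intermediate A (K = 0.710 /M, k = 13.0 /M/min)
    catalyst intermediate A ⇌ catalyst intermediate B (K = 7.60, k = 13.0 /min)
    catalyst intermediate B ⇌ free catalyst + target (K = 0.450 M, k = 1.00 /min)
    substrate + target → side product (k = 0.0590 /M/min)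

In this scheme the loss of substrate and target to side product contains no catalyst, as the limits supposed, while free catalyst, the resting state, holds 78.0% of the catalyst at the best time. Charged with 27.0 mM of free catalyst, all else as in the flask, the neighbour is reckoned by the same peak order from the east reading at 55.6%, and that neighbour flask reaches 54.9%.

The data were computed from invented constants; the scatter is artificial.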